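## Structural features

The target is a sesquiterpenoid diester on a cis-fused decalin. Ring A (C1–C5 and C10) and ring B (C5–C10) share the C5–C10 bond, and H5 and the C10 methyl group lie on the same face. There are five stereocentres: C3, C4, C5 and C10 are contiguous, C4 and C10 are fully substituted, and C7 sits across ring B next to the C8 ketone. C3 and C4 carry cis oxygen atoms (a secondary angelate and a tertiary acetate), and the C4 methyl group is syn to H5 and to the C10 methyl group.

The fragile groups are:
- the angelate, which isomerises to the tiglate under acid, base, nucleophiles or heat;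
- the tertiary acetate, which is hard to install and prone to elimination;
- the vicinal diester, where acyl migration threatens as soon as one oxygen is free;
- C7, which is epimerisable, although the required epimer is the stable one.

The real difficulty is the C3–C4–C5–C10 array: a hindered tertiary carbinol between an oxygenated secondary centre and a ring-fusion carbon that adjoins a quaternary centre, all in one absolute configuration. The key step exploits two features. Ring B has its quaternary C10 para to the isopropyl-bearing C7, the pattern of a reductively alkylated 4-isopropylbenzoic acid. C4 is a carbinol carbon bonded to C5, which is what addition of a C4 ketone to the C5=C6 bond of a cyclohexa-2,5-diene, with transfer of H7 to oxygen, leaves behind.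

## Logic of the disconnections

**25 to 24.** The C4 O–acetyl bond is cut first. The tertiary ester is the group most prone to elimination, and if it were present while the C3 oxygen was free it would migrate to the secondary position. The gain is a precursor with one sensitive ester fewer. The forward step must acylate a hindered tertiary alcohol without touching the Z-enoate or the ketone.

**24 to 21 and 22 (through 23).** The C3 O–acyl bond is cut next, because the unsaturated ester cannot survive hydrogenation and because a secondary hydroxyl differentiates itself from a tertiary one. This leaves 21, which has no sensitive group. The forward step must activate 22 without Z to E isomerisation.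

**21 to 19 (through 20).** The C6–H and C7–H bonds and the benzyl ether are restored in the backward sense. C7 is alpha to the ketone, so its configuration can be left to equilibration, and one hydrogenation removes both the alkene and the benzyl group. The gain is the loss of the C7 stereocentre. The demand is that the 7R epimer be the stable one. It should be, because it alone places isopropyl equatorial on ring B in the chair pair that avoids a syn-axial clash of the C4 and C10 methyl groups.

**19 to 18 to 16 (through 17).** The C8–O bond is cut back to a C6=C7–C8=C9 diene, which is exactly the unsaturation the ring-forming step leaves. Ring B is thereby freed of oxygen. The forward steps need boron to go to C8 rather than C9 and to leave the C6=C7 bond alone.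

**16 to 15.** The C4–C5 bond is cut, and the carbinol hydrogen returns to C7. This opens ring A, restores a symmetrical cyclohexa-2,5-diene and removes C4, C5 and C10 as stereocentres in one stroke. The forward step must choose one of two diastereotopic alkenes under the control of C3, and it needs H7 on the same face as the tether.

**15 to 14 to 13.** The C4–methyl bond and then the acyl–nitrogen bond are cut. This brings C4 to the carboxyl level, where an auxiliary can control C3. The forward steps must not epimerise C3 or over-add.

**13 to 11 and 8 (through 12).** The C2–C3 bond is cut, since C3 is the only stereocentre of 15 not erased by symmetry and the enolate of 11 has a defined facial bias. The fragments are an auxiliary glycolate and an achiral dienyl ethanol. The electrophile is an unactivated primary carbon, so the forward step uses the most reactive leaving group (12); an iodide would be too sluggish for this class of enolate.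

**11 to 9 and 10.** The N–acyl bond is cut to two commercial materials; the forward step is a routine acylation.

**8 to 6 to 4 (through 7 and 5).** The C2–O bond and then the C1=C2 bond are cut. C1 is neopentylic and flanked by two vinyl groups, so substitution, cation or radical chemistry at C1 would invite ring expansion or vinyl shifts. C2 is therefore attached by carbonyl olefination at C1 and oxygenated by anti-Markovnikov hydroboration. The forward step must hydroborate the monosubstituted alkene selectively.

**4 to 3 to 1 and 2.** The oxidation level of C1 is adjusted, then the C10–methyl bond is cut with rearomatisation. One reductive alkylation turns a flat aromatic acid into the quaternary, para-substituted ring B. The carboxyl group must end trans to isopropyl, which puts H7 on the tether face; this is secured by separation.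

## Other disconnections considered

**Alternative 1:** The cut is the C5–C6 bond of ring B, traced back to a [3,3] shift.
- Forward step: the potassium alkoxide of A1 (KH, 18-crown-6) would rearrange by an anionic oxy-Cope shift. A1 is a bicyclo[2.2.2]octene in which C8 is a tertiary carbinol carrying the 3-methylbut-1-en-2-yl group and C4=C5 is a silyl enol ether. C6 bonds to C5, the C3–C8 bond breaks, and A2 results.
- In favour: ring B arrives with the C8 ketone and the C7 isopropyl group in place, so the diene functionalisation of steps 10 and 11 is not needed. On this point the alternative is the better plan. The cis fusion follows from the bridged framework, which is as dependable as the tether constraint of step 9. The enol ether can only form toward C5, because the other alpha position is a bridgehead. An alkoxide-driven sigmatropic shift is also arguably more predictable than a Lewis-acid ene reaction of a ketone.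
- Against: A2 lacks the C3 oxygen, the C4 methyl group and the C4 carbinol. These would be added by enol ether oxidation at C3 and a face-selective methyl addition at C4 in the presence of the C8 carbonyl, under substrate control on a flexible cis-decalin. The absolute configuration would come from a mono-addition of a hindered alkenyl nucleophile to one of two enantiotopic carbonyl groups of a meso diketone, on the face that places the alkenyl group syn to the future enol ether bridge. The two faces differ little.
- Comparison: the chosen route fixes C3, C4, C5 and C10 together, whereas here the key step settles only C5 and C10. With the diketone synthesis and the ring A functionalisation, the step count should be equal to or above fourteen.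

**Alternative 2:** Two bonds are cut, C10–CH3 and C5–C6.
- Forward step: Me3Al would deliver methyl to C10 of A3, a 3-substituted cyclohex-2-enone whose side chain holds C9, the silyloxy-bearing C8, the isopropyl-bearing C7 and the iodomethyl carbon C6. The catalyst is copper thiophene-2-carboxylate, Cu(O2CC4H3S), with a chiral phosphoramidite. The aluminium enolate, made more nucleophilic with MeLi, would then displace iodide from C6 through C5 to give A4.
- In favour: the absolute configuration of the quaternary C10 comes from a catalyst rather than a stoichiometric auxiliary, which is better than the chosen plan. Two bonds and ring B form in one flask. The axial trajectory of enolate alkylation should give the cis fusion, which makes it the equal of step 9 on that point.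
- Against: the iodide is beta-branched and the aluminium enolate is a weak nucleophile, so ring closure is the doubtful half. The side chain needs two stereocentres (C7 and C8) made in advance, although C8 is later oxidised and C7 is epimerisable, and both may interfere with catalyst control. A4 has no oxygen at C3 and no methyl group at C4, so hydroxylation toward C3, methyl addition at C4, desilylation and oxidation at C8 must follow before the two acylations.
- Comparison: the conjugate methylation is as well-founded as the Birch step, but the late construction of C3 and C4 is less controlled than in the chosen plan. With the side-chain synthesis, the route is expected to be longer.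

**Alternative 3:** The cut is C1–C10 in ring A.
- Forward step: the alkoxide of A5 (KH, 18-crown-6) would undergo a [3,3] shift. A5 is a 2-vinylbicyclo[2.2.2]oct-5-en-2-ol whose core would come from cycloaddition of a dearomatised phenol (an o-quinol ether) with a simple terminal alkene, followed by vinyl addition. C1 bonds to C10, the C3–C8 bond breaks, and A6 results with ring A closed and ring B as a C8=C9 cyclohexene.
- In favour: this is the shortest access to a decalin with all fifteen skeletal carbons and with C4, C5, C7 and C10 set. It needs three or four steps from a phenol, against nine to reach 16, so it is clearly better in step economy. The C4 oxygen and methyl group are present from the start, so no hindered carbinol has to be made. The rigid precursor ties the relative configuration together, equal to the chosen plan for the cis fusion.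
- Against: quinol dienes dimerise quickly and the dienophile is unactivated, so the cycloaddition is the weak point. It must place isopropyl next to the bridgehead C8 and syn to the C9=C10 bridge. The adduct is racemic unless the dearomatisation is made asymmetric or a resolution is added, whereas the chosen plan takes its absolute configuration from an auxiliary. The shift must form a quaternary centre at a methyl-substituted alkene terminus. Afterwards the C3 ketone must be reduced to the alpha alcohol, C8=C9 hydroborated at C8 (the same regiochemical question as step 10, on a simpler alkene) and a tertiary acetal ether cleaved.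
- Comparison: it is shorter and mechanistically clean, but weaker on absolute configuration, which the single-enantiomer target makes decisive.

Key step: step 9

## Route

Remark: ring atoms carry eudesmane numbers throughout. In the monocyclic dienes, "trans to isopropyl" describes the substituent on the quaternary carbon that lies on the face opposite the isopropyl group. The facial bias of the methylation in step 1 is taken as unknown; the plan only requires that the isomer drawn as 3 can be separated.

Step 1
Reactants: 1 4-isopropylbenzoic acid; 2 iodomethane
Product: 3 1-methyl-4-isopropylcyclohexa-2,5-diene-1-carboxylic acid (CO2H trans to isopropyl)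
Conditions: Li, NH3(l)–THF, −78 °C; then MeI; NH4Cl, then H3O+; separation of the C10 epimers by crystallisation
Reagents that add atoms: none
Why: Birch reductive alkylation: the benzoate is reduced to the dihydro dianion, ammonia protonates C7 and the carboxylate-stabilised carbon C10 is methylated, so the quaternary centre blocks rearomatisation. The isopropyl group is remote, so both C10/C7 isomers should form; the one with the carboxyl group trans to isopropyl is kept because it places H7 on the future tether face.

Step 2
Reactants: 3 1-methyl-4-isopropylcyclohexa-2,5-diene-1-carboxylic acid (CO2H trans to isopropyl)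
Product: 4 (1-methyl-4-isopropylcyclohexa-2,5-dien-1-yl)methanol (CH2OH trans to isopropyl)
Conditions: LiAlH4, THF, 0 °C to reflux
Reagents that add atoms: none
Why: Hydride reduction of a carboxylic acid to the primary alcohol; the isolated ring alkenes are inert to LiAlH4 and no stereocentre is touched.

Step 3
Reactants: 4 (1-methyl-4-isopropylcyclohexa-2,5-dien-1-yl)methanol (CH2OH trans to isopropyl)
Product: 6 3-isopropyl-6-methyl-6-vinylcyclohexa-1,4-diene (vinyl trans to isopropyl), via aldehyde 5 (not isolated)
Conditions: Dess–Martin periodinane, NaHCO3, CH2Cl2, 0 °C to rt; short silica pad; then Ph3PCH3Br, KOt-Bu, THF, 0 °C to rt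
Reagents that add atoms: methylenetriphenylphosphorane C=P(c1ccccc1)(c1ccccc1)c1ccccc1
Why: Buffered Dess–Martin oxidation gives a non-enolisable aldehyde that is acid-sensitive and volatile, so it is methylenated at once by a Wittig reaction. C2 is thus attached without ever generating a cation, radical or leaving group at the neopentylic C1.

Step 4
Reactants: 6 3-isopropyl-6-methyl-6-vinylcyclohexa-1,4-diene (vinyl trans to isopropyl)
Product: 8 2-(1-methyl-4-isopropylcyclohexa-2,5-dien-1-yl)ethanol (hydroxyethyl trans to isopropyl), via B-alkyl borane 7 (not isolated)
Conditions: 9-BBN, THF, 0 °C to rt; then NaOH, H2O2, 0 °C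
Reagents that add atoms: hydrogen peroxide OO
Why: Anti-Markovnikov hydroboration–oxidation; 9-BBN reacts far faster with a monosubstituted alkene than with the hindered cis-disubstituted ring alkenes, so only the vinyl group should be converted.

Step 5
Reactants: 9 (S)-4-benzyl-1,3-oxazolidin-2-one; 10 benzyloxyacetyl chloride
Product: 11 (S)-4-benzyl-3-(2-benzyloxyacetyl)-1,3-oxazolidin-2-one
Conditions: n-BuLi, THF, −78 °C; then 10, −78 to 0 °C
Reagents that add atoms: none
Why: N-Acylation of the lithiated oxazolidinone by the acid chloride, the standard preparation of an auxiliary glycolate.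

Step 6
Reactants: 8 2-(1-methyl-4-isopropylcyclohexa-2,5-dien-1-yl)ethanol (hydroxyethyl trans to isopropyl); 11 (S)-4-benzyl-3-(2-benzyloxyacetyl)-1,3-oxazolidin-2-one
Product: 13 (S)-4-benzyl-3-[(2R)-2-benzyloxy-4-(1-methyl-4-isopropylcyclohexa-2,5-dien-1-yl)butanoyl]-1,3-oxazolidin-2-one, via triflate 12 (not isolated)
Conditions: 8, Tf2O, 2,6-lutidine, CH2Cl2, −78 °C; separately 11 (2 equiv), NaN(SiMe3)2, THF, −78 °C; then 12 added, −78 to −45 °C
Reagents that add atoms: none
Why: Evans-type alkylation of the chelated Z sodium enolate; the electrophile approaches anti to the auxiliary benzyl group, which sets C3 as R, and diastereomers are separable. A primary triflate is used because glycolate imide enolates are weak, thermally fragile nucleophiles that should not alkylate an unactivated iodide before they decompose.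

Step 7
Reactants: 13 (S)-4-benzyl-3-[(2R)-2-benzyloxy-4-(1-methyl-4-isopropylcyclohexa-2,5-dien-1-yl)butanoyl]-1,3-oxazolidin-2-one
Product: 14 (2R)-2-benzyloxy-N-methoxy-N-methyl-4-(1-methyl-4-isopropylcyclohexa-2,5-dien-1-yl)butanamide
Conditions: AlMe3, MeNH(OMe)·HCl, CH2Cl2, 0 °C to rt; aq. potassium sodium tartrate
Reagents that add atoms: N,O-dimethylhydroxylamine hydrochloride CNOC.Cl
Why: Transamination of the imide with the aluminium amide gives the Weinreb amide and releases the auxiliary; coordination of aluminium by the alpha-alkoxy oxygen should direct attack to the exocyclic carbonyl, and C3 is not enolised under these conditions.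

Step 8
Reactants: 14 (2R)-2-benzyloxy-N-methoxy-N-methyl-4-(1-methyl-4-isopropylcyclohexa-2,5-dien-1-yl)butanamide
Product: 15 (3R)-3-benzyloxy-5-(1-methyl-4-isopropylcyclohexa-2,5-dien-1-yl)pentan-2-one (chain trans to isopropyl)
Conditions: MeMgBr, THF, 0 °C; NH4Cl
Reagents that add atoms: methylmagnesium bromide C[Mg]Br
Why: Weinreb ketone synthesis: the chelated tetrahedral intermediate survives until work-up, so no tertiary alcohol forms and the alpha-alkoxy centre keeps its configuration.

Step 9
Reactants: 15 (3R)-3-benzyloxy-5-(1-methyl-4-isopropylcyclohexa-2,5-dien-1-yl)pentan-2-one (chain trans to isopropyl)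
Product: 16 (3R,4S,5S,10R)-3-benzyloxy-5βH-eudesma-6,8-dien-4-ol (cis-fused; 3α-benzyloxy, 4α-hydroxy)
Conditions: MeAlCl2 (2.2 equiv), CH2Cl2, −78 to −30 °C; aq. potassium sodium tartrate
Reagents that add atoms: none
Why: Two equivalents of MeAlCl2 should convert the alpha-benzyloxy ketone into a five-membered chelate whose carbonyl carbon C4 is strongly electrophilic; C4 then bonds to C5 of a ring alkene on the tether face while the carbonyl oxygen takes the doubly allylic hydrogen from C7 through a six-membered transition state and the alkene moves to C6=C7, an intramolecular carbonyl-ene reaction. The closest known reaction type is the Lewis-acid ene or Prins cyclisation of aldehydes tethered to the quaternary carbon of Birch-derived cyclohexa-2,5-dienes, with a chelated alpha-alkoxy methyl ketone in place of the aldehyde. Ring A closes as a six-membered ring in the exo sense with respect to the C5=C6 bond, and because the tether leaves from C10 next to C5 it can only reach the face it sits on, so the fusion is cis. C5 is therefore set by the tether (H5 syn to the C10 methyl group), and C4 follows from the need for the oxygen to lie under ring B to reach H7, which leaves the C4 methyl group outside and the hydroxyl axial on the new chair (4S). C10 becomes stereogenic through the choice between the two diastereotopic alkenes, and C3 makes that choice: only the chair with the benzyloxy group equatorial keeps the two oxygen atoms close enough for chelation, and that chair uses the alkene that gives 10R. The step needs this group selection, a concerted ene pathway in preference to Prins ionisation with chloride capture, and no enolisation of the ketone. The substrate supplies the cis relation of H7 and the tether from step 1 and a C7–H bond aligned with the pi system, and the methyl–aluminium bond scavenges protons that would otherwise isomerise the diene.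

Step 10
Reactants: 16 (3R,4S,5S,10R)-3-benzyloxy-5βH-eudesma-6,8-dien-4-ol
Product: 18 (3R,4S,5S,10R)-3-benzyloxy-5βH-eudesm-6-ene-4,8-diol (C8 epimers), via C8 allylborane 17 (not isolated)
Conditions: Sia2BH (from BH3·THF and 2-methylbut-2-ene, 3 equiv), THF, −10 to 0 °C; then NaOH, H2O2, 0 °C
Reagents that add atoms: hydrogen peroxide OO
Why: Hydroboration–oxidation of a cyclic 1,3-diene, which takes boron at an inner diene carbon to give the allylic borane; here that carbon is C8, also the less hindered end of the disubstituted alkene because C9 is neopentylic, while the trisubstituted C6=C7 bond is too hindered for a dialkylborane. The C8 configuration is immaterial because it is oxidised next.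

Step 11
Reactants: 18 (3R,4S,5S,10R)-3-benzyloxy-5βH-eudesm-6-ene-4,8-diol (C8 epimers)
Product: 19 (3R,4S,5S,10R)-3-benzyloxy-4-hydroxy-5βH-eudesm-6-en-8-one
Conditions: Dess–Martin periodinane, NaHCO3, CH2Cl2, 0 °C to rt
Reagents that add atoms: none
Why: Oxidation of the secondary allylic alcohol to the enone; the tertiary C4 hydroxyl cannot be oxidised, and neutral conditions avoid a vinylogous retro-aldol opening of the C4–C5 bond and epimerisation at the gamma carbon C5.

Step 12
Reactants: 19 (3R,4S,5S,10R)-3-benzyloxy-4-hydroxy-5βH-eudesm-6-en-8-one
Product: 21 (3R,4S,5S,7R,10R)-3,4-dihydroxy-5βH-eudesman-8-one, via C7-epimeric ketodiol 20 (not isolated)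
Conditions: H2 (1 atm), Pd/C, EtOAc–MeOH, rt; filter; then NaOMe (0.2 equiv), MeOH, rt
Reagents that add atoms: none
Why: Catalytic hydrogenation saturates the enone alkene and hydrogenolyses the benzyl ether in one operation. Methoxide then equilibrates C7 through the enolate to the epimer with isopropyl equatorial on ring B in the chair pair that avoids a syn-axial clash of the C4 and C10 methyl groups, which is 7R; no beta-hydroxy ketone is present, so retro-aldol cleavage is not possible.

Step 13
Reactants: 21 (3R,4S,5S,7R,10R)-3,4-dihydroxy-5βH-eudesman-8-one; 22 angelic acid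
Product: 24 (3R,4S,5S,7R,10R)-3-angeloyloxy-4-hydroxy-5βH-eudesman-8-one, via mixed anhydride 23 (not isolated)
Conditions: 22, 2,4,6-trichlorobenzoyl chloride, Et3N, toluene, rt; then 21, 75 °C
Reagents that add atoms: none
Why: Yamaguchi esterification through the mixed anhydride, an activation that tolerates the Z-enoate when no nucleophilic catalyst is added; the secondary equatorial C3 hydroxyl should react in preference to the tertiary C4 hydroxyl, and an acyl group on the secondary oxygen has no tendency to migrate to the tertiary one.

Step 14
Reactants: 24 (3R,4S,5S,7R,10R)-3-angeloyloxy-4-hydroxy-5βH-eudesman-8-one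
Product: 25 (3R,4S,5S,7R,10R)-4-acetoxy-3-angeloyloxy-5βH-eudesman-8-one (CNP0322180.1)
Conditions: Ac2O, Sc(OTf)3 (5 mol %), MeCN, −20 °C
Reagents that add atoms: acetic anhydride CC(=O)OC(C)=O
Why: Lewis-acid-catalysed acetylation, a method suited to hindered tertiary alcohols at low temperature, where elimination of the carbinol and Z to E isomerisation of the angelate should stay slow; no stereocentre is affected.

## Compound list

1 | 4-isopropylbenzoic acid | CC(C)c1ccc(cc1)C(O)=O | starting material
2 | iodomethane | CI | starting material
3 | 1-methyl-4-isopropylcyclohexa-2,5-diene-1-carboxylic acid (CO2H trans to isopropyl) | C[C@@]1(C(=O)O)C=C[C@@H](C(C)C)C=C1 | intermediate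
4 | (1-methyl-4-isopropylcyclohexa-2,5-dien-1-yl)methanol (CH2OH trans to isopropyl) | C[C@@]1(CO)C=C[C@@H](C(C)C)C=C1 | intermediate
5 | 1-methyl-4-isopropylcyclohexa-2,5-diene-1-carbaldehyde (CHO trans to isopropyl) | C[C@@]1(C=O)C=C[C@@H](C(C)C)C=C1 | intermediate
6 | 3-isopropyl-6-methyl-6-vinylcyclohexa-1,4-diene (vinyl trans to isopropyl) | C[C@@]1(C=C)C=C[C@@H](C(C)C)C=C1 | intermediate
7 | 9-[2-(1-methyl-4-isopropylcyclohexa-2,5-dien-1-yl)ethyl]-9-borabicyclo[3.3.1]nonane | C[C@@]1(CCB2C3CCCC2CCC3)C=C[C@@H](C(C)C)C=C1 | intermediate
8 | 2-(1-methyl-4-isopropylcyclohexa-2,5-dien-1-yl)ethanol (hydroxyethyl trans to isopropyl) | C[C@@]1(CCO)C=C[C@@H](C(C)C)C=C1 | intermediate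
9 | (S)-4-benzyl-1,3-oxazolidin-2-one | O=C1N[C@@H](Cc2ccccc2)CO1 | starting material
10 | benzyloxyacetyl chloride | O=C(Cl)COCc1ccccc1 | starting material
11 | (S)-4-benzyl-3-(2-benzyloxyacetyl)-1,3-oxazolidin-2-one | O=C(COCc1ccccc1)N1[C@@H](Cc2ccccc2)COC1=O | intermediate
12 | 2-(1-methyl-4-isopropylcyclohexa-2,5-dien-1-yl)ethyl trifluoromethanesulfonate | C[C@@]1(CCOS(=O)(=O)C(F)(F)F)C=C[C@@H](C(C)C)C=C1 | intermediate
13 | (S)-4-benzyl-3-[(2R)-2-benzyloxy-4-(1-methyl-4-isopropylcyclohexa-2,5-dien-1-yl)butanoyl]-1,3-oxazolidin-2-one | C[C@@]1(CC[C@@H](OCc2ccccc2)C(=O)N3[C@@H](Cc4ccccc4)COC3=O)C=C[C@@H](C(C)C)C=C1 | intermediate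
14 | (2R)-2-benzyloxy-N-methoxy-N-methyl-4-(1-methyl-4-isopropylcyclohexa-2,5-dien-1-yl)butanamide | C[C@@]1(CC[C@@H](OCc2ccccc2)C(=O)N(C)OC)C=C[C@@H](C(C)C)C=C1 | intermediate
15 | (3R)-3-benzyloxy-5-(1-methyl-4-isopropylcyclohexa-2,5-dien-1-yl)pentan-2-one (methyl cis to isopropyl) | C[C@@]1(CC[C@@H](OCc2ccccc2)C(C)=O)C=C[C@@H](C(C)C)C=C1 | intermediate
16 | (3R,4S,5S,10R)-3-benzyloxy-5βH-eudesma-6,8-dien-4-ol (cis-fused) | c1ccccc1CO[C@@H]2CC[C@]3(C)C=CC(C(C)C)=C[C@@H]3[C@]2(C)O | intermediate
17 | C8 disiamylborane of 16 (allylborane; C4 hydroxyl drawn free, C8 left open) | c1ccccc1CO[C@@H]2CC[C@]3(C)CC(B(C(C)C(C)C)C(C)C(C)C)C(C(C)C)=C[C@@H]3[C@]2(C)O | intermediate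
18 | (3R,4S,5S,10R)-3-benzyloxy-5βH-eudesm-6-ene-4,8-diol (C8 left open, both epimers serve) | c1ccccc1CO[C@@H]2CC[C@]3(C)CC(O)C(C(C)C)=C[C@@H]3[C@]2(C)O | intermediate
19 | (3R,4S,5S,10R)-3-benzyloxy-4-hydroxy-5βH-eudesm-6-en-8-one | c1ccccc1CO[C@@H]2CC[C@]3(C)CC(=O)C(C(C)C)=C[C@@H]3[C@]2(C)O | intermediate
20 | (3R,4S,5S,10R)-3,4-dihydroxy-5βH-eudesman-8-one as C7 epimers (C7 left open) | O[C@@H]1CC[C@]2(C)CC(=O)C(C(C)C)C[C@@H]2[C@]1(C)O | intermediate
21 | (3R,4S,5S,7R,10R)-3,4-dihydroxy-5βH-eudesman-8-one | O[C@@H]1CC[C@]2(C)CC(=O)[C@@H](C(C)C)C[C@@H]2[C@]1(C)O | intermediate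
22 | angelic acid, (Z)-2-methylbut-2-enoic acid | C/C=C(/C)C(=O)O | starting material
23 | angelic 2,4,6-trichlorobenzoic anhydride | C/C=C(/C)C(=O)OC(=O)c1c(Cl)cc(Cl)cc1Cl | intermediate
24 | (3R,4S,5S,7R,10R)-3-angeloyloxy-4-hydroxy-5βH-eudesman-8-one | C/C=C(/C)C(=O)O[C@@H]1CC[C@]2(C)CC(=O)[C@@H](C(C)C)C[C@@H]2[C@]1(C)O | intermediate
25 | (3R,4S,5S,7R,10R)-4-acetoxy-3-angeloyloxy-5βH-eudesman-8-one (CNP0322180.1) | C/C=C(/C)C(=O)O[C@@H]1CC[C@]2(C)CC(=O)[C@@H](C(C)C)C[C@@H]2[C@]1(C)OC(C)=O | target

## Step count and least certain steps

Total: 14 steps. Longest linear sequence: 13 steps (steps 1–4 and 6–14); step 5 is a one-step branch.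

**Step 9 (key step).** The ketone is a weaker enophile than an aldehyde. Bond formation may therefore become stepwise, with hydride shift, chloride capture or loss of the wrong proton. It may also run through a non-chelated arrangement, which would erode the choice between the two ring alkenes.
Fallback, from 14 back to 16: reduction of 14 with i-Bu2AlH (THF, −78 °C) would give (2R)-2-benzyloxy-4-(1-methyl-4-isopropylcyclohexa-2,5-dien-1-yl)butanal F1. This aldehyde, the enophile class for which the cyclisation type is established, would be closed with MeAlCl2 to 3α-benzyloxy-15-nor-5βH-eudesma-6,8-dien-4α-ol F2. Dess–Martin oxidation would give 3α-benzyloxy-15-nor-5βH-eudesma-6,8-dien-4-one F3. MeMgBr with CeCl3 (THF, −78 °C) should then add from the convex face, away from ring B, and return 16.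

**Step 6.** C-alkylation of the glycolate enolate by an unactivated primary electrophile may be too slow, so that enolate decomposition or elimination of the triflate takes over.
Fallback, from aldehyde 5 back to 15: a Horner–Wadsworth–Emmons reaction of 5 with dimethyl (3,3-dimethoxy-2-oxobutyl)phosphonate (LiCl, i-Pr2NEt, MeCN) would give (E)-4,4-dimethoxy-1-(1-methyl-4-isopropylcyclohexa-2,5-dien-1-yl)pent-1-en-3-one F4. Conjugate reduction with [(Ph3P)CuH]6 would give 2,2-dimethoxy-5-(1-methyl-4-isopropylcyclohexa-2,5-dien-1-yl)pentan-3-one F5. Corey–Bakshi–Shibata reduction with the (S)-methyl oxazaborolidine and catecholborane, chosen so that the ring alkenes are not hydroborated, would give (3R)-2,2-dimethoxy-5-(1-methyl-4-isopropylcyclohexa-2,5-dien-1-yl)pentan-3-ol F6. Benzylation (NaH, BnBr) would give the benzyl ether ketal F7, and mild aqueous acid would release 15.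

**Step 10.** Boron may add at C9, or the allylic borane may undergo a 1,3-shift to C6 before oxidation, because both ends of the C8=C9 bond are flanked by substituted carbons.
Fallback, from 16 back to 18: hydrogenation with RhCl(PPh3)3 should saturate only the disubstituted C8=C9 bond and give (3R,4S,5S,10S)-3-benzyloxy-5βH-eudesm-6-en-4-ol F8. Allylic oxidation with SeO2 and t-BuOOH, which attacks the ring methylene on the more substituted alkene carbon, would install the C8 hydroxyl and return 18.

**Step 1.** Facial discrimination in the methylation may be poor, and the two diastereomeric acids may not separate by crystallisation.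
Fallback, from 4 back to 4: the unseparated acids would be reduced as in step 2. The alcohol mixture would be converted with 3,5-dinitrobenzoyl chloride and pyridine into crystalline esters, and (1-methyl-4-isopropylcyclohexa-2,5-dien-1-yl)methyl 3,5-dinitrobenzoate F9 (ester trans to isopropyl) would be isolated by fractional crystallisation. Saponification with LiOH would return pure 4.

**Step 13.** The angeloyl group may isomerise to the tigloyl group during activation or heating.
Fallback, from 21 back to 24: the C3 hydroxyl would be esterified with 2-[bis(2,2,2-trifluoroethoxy)phosphoryl]propanoic acid (DCC, DMAP) to the phosphonopropanoate F10. A Still–Gennari olefination with acetaldehyde (KN(SiMe3)2, 18-crown-6, THF, −78 °C) would then build the Z-enoate in place and give 24.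

**Step 14.** Acylation may be incomplete, or the tertiary carbinol may ionise and eliminate, because C4 is flanked by the C3 ester and the ring fusion.
Fallback, from 21 back to 25, with the order of acylations reversed: trimethyl orthoacetate and camphorsulfonic acid would give the cyclic 3,4-orthoacetate F11. Its mild acid hydrolysis opens to the axial ester, here the tertiary one, and would give (3R,4S,5S,7R,10R)-4-acetoxy-3-hydroxy-5βH-eudesman-8-one F12. Angeloylation of F12 as in step 13, kept free of strong base to prevent acetyl migration, would give 25.

## Further compounds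

F1 | step 9 | (2R)-2-benzyloxy-4-(1-methyl-4-isopropylcyclohexa-2,5-dien-1-yl)butanal | C[C@@]1(CC[C@@H](OCc2ccccc2)C=O)C=C[C@@H](C(C)C)C=C1
F2 | step 9 | 3α-benzyloxy-15-nor-5βH-eudesma-6,8-dien-4α-ol | c1ccccc1CO[C@@H]2CC[C@]3(C)C=CC(C(C)C)=C[C@@H]3[C@@H]2O
F3 | step 9 | 3α-benzyloxy-15-nor-5βH-eudesma-6,8-dien-4-one | c1ccccc1CO[C@@H]2CC[C@]3(C)C=CC(C(C)C)=C[C@@H]3C2=O
F4 | step 6 | (E)-4,4-dimethoxy-1-(1-methyl-4-isopropylcyclohexa-2,5-dien-1-yl)pent-1-en-3-one | C[C@@]1(/C=C/C(=O)C(C)(OC)OC)C=C[C@@H](C(C)C)C=C1
F5 | step 6 | 2,2-dimethoxy-5-(1-methyl-4-isopropylcyclohexa-2,5-dien-1-yl)pentan-3-one | C[C@@]1(CCC(=O)C(C)(OC)OC)C=C[C@@H](C(C)C)C=C1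
F6 | step 6 | (3R)-2,2-dimethoxy-5-(1-methyl-4-isopropylcyclohexa-2,5-dien-1-yl)pentan-3-ol | C[C@@]1(CC[C@@H](O)C(C)(OC)OC)C=C[C@@H](C(C)C)C=C1
F7 | step 6 | (3R)-3-benzyloxy-2,2-dimethoxy-5-(1-methyl-4-isopropylcyclohexa-2,5-dien-1-yl)pentane | C[C@@]1(CC[C@@H](OCc2ccccc2)C(C)(OC)OC)C=C[C@@H](C(C)C)C=C1
F8 | step 10 | (3R,4S,5S,10S)-3-benzyloxy-5βH-eudesm-6-en-4-ol | c1ccccc1CO[C@@H]2CC[C@]3(C)CCC(C(C)C)=C[C@@H]3[C@]2(C)O
F9 | step 1 | (1-methyl-4-isopropylcyclohexa-2,5-dien-1-yl)methyl 3,5-dinitrobenzoate (ester trans to isopropyl) | C[C@@]1(COC(=O)c2cc(cc(c2)[N+](=O)[O-])[N+](=O)[O-])C=C[C@@H](C(C)C)C=C1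
F10 | step 13 | (3R,4S,5S,7R,10R)-4-hydroxy-8-oxo-5βH-eudesman-3-yl 2-[bis(2,2,2-trifluoroethoxy)phosphoryl]propanoate | CC(C(=O)O[C@@H]1CC[C@]2(C)CC(=O)[C@@H](C(C)C)C[C@@H]2[C@]1(C)O)P(=O)(OCC(F)(F)F)OCC(F)(F)F
F11 | step 14 | 3,4-O-(1-methoxyethylidene) derivative of 21 (cyclic orthoacetate, orthoester carbon left open) | COC1(C)O[C@@H]2CC[C@]3(C)CC(=O)[C@@H](C(C)C)C[C@@H]3[C@]2(C)O1
F12 | step 14 | (3R,4S,5S,7R,10R)-4-acetoxy-3-hydroxy-5βH-eudesman-8-one | O[C@@H]1CC[C@]2(C)CC(=O)[C@@H](C(C)C)C[C@@H]2[C@]1(C)OC(C)=O
A1 | alternative 1 | 6-(tert-butyldimethylsilyloxy)-4-methyl-2-(3-methylbut-1-en-2-yl)bicyclo[2.2.2]oct-5-en-2-ol (alkenyl group syn to the enol ether bridge) | CC(C)C(=C)[C@]1(O)C[C@@]2(C)CC[C@@H]1C(O[Si](C)(C)C(C)(C)C)=C2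
A2 | alternative 1 | cis-4-(tert-butyldimethylsilyloxy)-10-methyl-7-isopropyloctal-3-en-8-one (eudesmane numbering) | C1=C(O[Si](C)(C)C(C)(C)C)[C@H]2C[C@H](C(C)C)C(=O)C[C@@]2(C)CC1
A3 | alternative 2 | 3-[(2S,3R)-2-(tert-butyldimethylsilyloxy)-3-(iodomethyl)-4-methylpentyl]cyclohex-2-en-1-one | O=C1C=C(C[C@H](O[Si](C)(C)C(C)(C)C)[C@@H](C(C)C)CI)CCC1
A4 | alternative 2 | cis-8-(tert-butyldimethylsilyloxy)-10-methyl-7-isopropyldecalin-4-one (eudesmane numbering) | C1CC[C@]2(C)C[C@H](O[Si](C)(C)C(C)(C)C)[C@@H](C(C)C)C[C@@H]2C1=O
A5 | alternative 3 | 7-isopropyl-3-(methoxymethoxy)-3,5-dimethyl-2-vinylbicyclo[2.2.2]oct-5-en-2-ol (vinyl and isopropyl syn to the alkene bridge) | C=C[C@@]1(O)[C@H]2C=C(C)[C@H](C[C@@H]2C(C)C)[C@]1(C)OCOC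
A6 | alternative 3 | cis-4-(methoxymethoxy)-4,10-dimethyl-7-isopropyloctal-8-en-3-one (eudesmane numbering) | O=C1CC[C@]2(C)C=C[C@@H](C(C)C)C[C@@H]2[C@]1(C)OCOC
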